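**Retrosynthetic overview** (benzofuran numbering: O1, C2, C3, C3a, C4–C7, C7a)

1. Last cut is the C3–O acyl bond: trans-alcohol 14 (O6 silylated as 15) plus (Z)-2-(acetoxymethyl)but-2-enoic acid 21; the Z geometry of 21 comes from bromine–lithium exchange and carboxylation of a (Z)-bromoalkene made from crotonaldehyde.
2. The dihydrofuran ring is formed second: O1–C2 by 5-exo Tsuji–Trost closure of the C7a phenol onto the π-allyl from primary allylic acetate 13, with the C3 carbinol steering C2 to trans.
3. Ring A is formed first and carries the strategy. Its carbons in the linear 1,2,4,5 pattern (C3a side arm, C5 acetyl, C6–OH, C7a–O) map onto the acetate end C3a–C7a of hydroxy ester 8, a one-carbon C4 and the acetyl–C5–C6–C7 acetylacetone unit of 9; bonds C3a–C4 and C7–C7a are made in one flask.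
4. Ester 8 comes from enal 5 by an (S)-HYTRA acetate aldol that sets C3; enal 5 comes from prenyl acetate.

Key step: step 7

Remark: lithium or magnesium enolates, alkoxides and organometallic species that are only the metallated form of a numbered or F-labelled compound are described in the text and carry no label of their own.

**Route**

Step 1
Reactants: 1 3-methylbut-2-en-1-yl acetate (prenyl acetate)
Product: 2 (2E)-4-hydroxy-3-methylbut-2-en-1-yl acetate
Conditions: SeO2 (cat.), tBuOOH, CH2Cl2, rt
Reagents that add atoms: tert-butyl hydroperoxide, CC(C)(C)OO (oxygen source); selenium dioxide, O=[Se]=O (catalytic oxygen carrier)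
Why: SeO2/tBuOOH allylic oxidation (ene reaction, then [2,3]-sigmatropic shift) should hydroxylate only the methyl group trans to the acetoxymethyl chain, which fixes the E geometry used later; any over-oxidised enal is removed by chromatography.

Step 2
Reactants: 2 (2E)-4-hydroxy-3-methylbut-2-en-1-yl acetate
Product: 3 (2E)-4-[tert-butyl(dimethyl)silyl]oxy-3-methylbut-2-en-1-yl acetate
Conditions: TBSCl, imidazole, DMF, 0 °C → rt
Reagents that add atoms: tert-butyldimethylsilyl chloride, CC(C)(C)[Si](C)(C)Cl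
Why: imidazole-promoted silylation of a primary alcohol; the acetate is untouched.

Step 3
Reactants: 3 (2E)-4-[tert-butyl(dimethyl)silyl]oxy-3-methylbut-2-en-1-yl acetate
Product: 4 (2E)-4-[tert-butyl(dimethyl)silyl]oxy-3-methylbut-2-en-1-ol
Conditions: K2CO3 (cat.), MeOH, rt
Reagents that add atoms: none
Why: carbonate-catalysed transesterification removes the acetate, and a primary TBS ether is stable under these conditions.

Step 4
Reactants: 4 (2E)-4-[tert-butyl(dimethyl)silyl]oxy-3-methylbut-2-en-1-ol
Product: 5 (2E)-4-[tert-butyl(dimethyl)silyl]oxy-3-methylbut-2-enal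
Conditions: TEMPO (cat.), PhI(OAc)2, CH2Cl2, rt
Reagents that add atoms: none
Why: oxoammonium (TEMPO) oxidation of an allylic alcohol should stop at the enal without E/Z isomerisation.

Step 5
Reactants: 5 (2E)-4-[tert-butyl(dimethyl)silyl]oxy-3-methylbut-2-enal; 6 (1S)-2-hydroxy-1,2,2-triphenylethyl acetate ((S)-HYTRA)
Product: 7 (1S)-2-hydroxy-1,2,2-triphenylethyl (3S,4E)-6-[tert-butyl(dimethyl)silyl]oxy-3-hydroxy-5-methylhex-4-enoate
Conditions: 6, LiN(iPr)2 (2.2 equiv), THF, −78 → 0 °C; MgBr2·OEt2, −78 °C; 5, −100 °C; aq. NH4Cl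
Reagents that add atoms: none
Why: HYTRA acetate aldol: the doubly deprotonated (S)-auxiliary acetate should add to the Si face of the enal and so set the (3S) carbinol (the later C3); the minor diastereomer should be removable by crystallisation.

Step 6
Reactants: 7 (1S)-2-hydroxy-1,2,2-triphenylethyl (3S,4E)-6-[tert-butyl(dimethyl)silyl]oxy-3-hydroxy-5-methylhex-4-enoate
Product: 8 methyl (3S,4E)-6-[tert-butyl(dimethyl)silyl]oxy-3-hydroxy-5-methylhex-4-enoate
Conditions: K2CO3, MeOH, rt
Reagents that add atoms: methanol, CO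
Why: mild carbonate-mediated transesterification releases the methyl ester and the auxiliary diol without retro-aldol cleavage or dehydration of the β-hydroxy ester.

Step 7
Reactants: 8 methyl (3S,4E)-6-[tert-butyl(dimethyl)silyl]oxy-3-hydroxy-5-methylhex-4-enoate; 9 3-(ethoxymethylidene)pentane-2,4-dione
Product: 11 1-[5-[(1R,2E)-4-[tert-butyl(dimethyl)silyl]oxy-1-hydroxy-3-methylbut-2-en-1-yl]-2,4-dihydroxyphenyl]ethan-1-one, via acyclic alkylidene diketone adduct 10 (not isolated)
Conditions: 8, LiN(iPr)2 (2.2 equiv), THF, −78 → −30 °C; 9, −78 → −40 °C; LiN(iPr)2 (2.5 equiv), −78 → 0 °C; aq. NH4Cl (pH about 6), 0 °C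
Reagents that add atoms: none
Why: Proposed new method: the lithium alkoxide–enolate of 8 should add through its α-carbon to the ethoxymethylene carbon of 9 and expel ethoxide (bond C3a–C4, adduct 10), and the second charge of base should convert 10 into a polyanion whose acetyl methyl carbon attacks the ester carbonyl and expels methoxide (bond C7–C7a), after which the acyl cyclohexadienone enolises irreversibly to the resorcinol; the closest known reaction types are the C-alkylation and conjugate addition of β-hydroxy ester dianions (Fráter–Seebach chemistry), the addition–elimination of lithium enolates to alkoxymethylene 1,3-dicarbonyl compounds, and the polyketide-type Claisen cyclisation of β-diketone polyanions onto esters. Ring A closes in a 6-(enolexo)-exo-trig Claisen mode, and the geometry for it is always available because C5 carries two acetyl groups, one of which is cis to the ester arm. No stereocentre is formed; the C3 carbinol from step 5 rides through as its lithium alkoxide, which is not a leaving group for E1cB loss and, once C3a is deprotonated, cannot leave by retro-aldol cleavage (its descriptor changes from S to R only through the priority rules). The step needs carbon and not oxygen to react at both stages (closure through the enolate oxygen would give a 2-pyranone), which the hard lithium polyanion with charge on the terminal methyl carbon and the irreversible aromatisation should secure. Regiochemistry needs no further control: the ester is nucleophilic at C3a and electrophilic at C7a, and 9 is electrophilic at C4 and nucleophilic at C7, so acetyl must end at C5 and the side arm at C3a.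

Step 8
Reactants: 11 1-[5-[(1R,2E)-4-[tert-butyl(dimethyl)silyl]oxy-1-hydroxy-3-methylbut-2-en-1-yl]-2,4-dihydroxyphenyl]ethan-1-one
Product: 12 1-[5-[(1R,2E)-1,4-dihydroxy-3-methylbut-2-en-1-yl]-2,4-dihydroxyphenyl]ethan-1-one
Conditions: Bu4NF, AcOH (1:1.2), THF, 0 °C
Reagents that add atoms: none
Why: buffered fluoride desilylation of the primary TBS ether; the near-neutral medium should keep the o,p-dihydroxybenzylic allylic alcohol from ionising (acid) or forming a quinone methide (base).

Step 9
Reactants: 12 1-[5-[(1R,2E)-1,4-dihydroxy-3-methylbut-2-en-1-yl]-2,4-dihydroxyphenyl]ethan-1-one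
Product: 13 (2E,4R)-4-(5-acetyl-2,4-dihydroxyphenyl)-4-hydroxy-2-methylbut-2-en-1-yl acetate
Conditions: immobilised Candida antarctica lipase B, vinyl acetate, THF, 30 °C
Reagents that add atoms: vinyl acetate, C=COC(C)=O
Why: lipase-catalysed transesterification with an enol ester acylates the primary alcohol and should leave the two phenols and the hindered secondary benzylic alcohol untouched, which a chloroformate or anhydride with base would not.

Step 10
Reactants: 13 (2E,4R)-4-(5-acetyl-2,4-dihydroxyphenyl)-4-hydroxy-2-methylbut-2-en-1-yl acetate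
Product: 14 1-[(2R,3S)-3,6-dihydroxy-2-(prop-1-en-2-yl)-2,3-dihydro-1-benzofuran-5-yl]ethan-1-one
Conditions: Pd2(dba)3·CHCl3 (2.5 mol%), PPh3 (10 mol%), Et3N, THF, 40 °C
Reagents that add atoms: none
Why: Tsuji–Trost O-allylation: zerovalent palladium ionises the allylic acetate and the C7a phenoxide attacks the internal allyl terminus in a 5-exo mode (O1–C2), leaving the isopropenyl group; the π-allyl faces interconvert through the unsubstituted CH2 terminus and the closure is reversible, so the (S)-carbinol at C3 should direct the new C2 centre to the more stable trans (2R) arrangement.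

Step 11
Reactants: 14 1-[(2R,3S)-3,6-dihydroxy-2-(prop-1-en-2-yl)-2,3-dihydro-1-benzofuran-5-yl]ethan-1-one
Product: 15 1-[(2R,3S)-6-[tert-butyl(dimethyl)silyl]oxy-3-hydroxy-2-(prop-1-en-2-yl)-2,3-dihydro-1-benzofuran-5-yl]ethan-1-one
Conditions: TBSCl (1.05 equiv), imidazole, CH2Cl2, 0 °C → rt
Reagents that add atoms: tert-butyldimethylsilyl chloride, CC(C)(C)[Si](C)(C)Cl
Why: silylation is faster at the acidic phenol than at the hindered secondary benzylic alcohol, so one equivalent should mask only O6; this blocks aryl ester formation and quinone methide chemistry in step 16.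

Step 12
Reactants: 16 (2E)-but-2-enal (crotonaldehyde)
Product: 18 (2Z)-2-bromobut-2-enal, via 2,3-dibromobutanal 17 (not isolated)
Conditions: Br2, CH2Cl2, −10 °C; then Et3N, 0 °C → rt
Reagents that add atoms: bromine, BrBr
Why: bromine addition followed by E1cB loss of HBr from the α-position should give the thermodynamically preferred bromoenal with CHO trans to the methyl group (Z).

Step 13
Reactants: 18 (2Z)-2-bromobut-2-enal
Product: 19 (2Z)-2-bromobut-2-en-1-ol
Conditions: NaBH4, CeCl3·7H2O, MeOH, 0 °C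
Reagents that add atoms: none
Why: Luche 1,2-reduction of the enal leaves the alkene geometry and the vinyl bromide untouched.

Step 14
Reactants: 19 (2Z)-2-bromobut-2-en-1-ol
Product: 20 (2Z)-2-(hydroxymethyl)but-2-enoic acid
Conditions: tBuLi (3.1 equiv), Et2O, −78 °C; CO2, −78 °C → rt; aq. HCl
Reagents that add atoms: carbon dioxide, O=C=O
Why: O-deprotonation and bromine–lithium exchange give a configurationally stable vinyllithium that is carboxylated with retention, which places CO2H cis to the methyl group (Z).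

Step 15
Reactants: 20 (2Z)-2-(hydroxymethyl)but-2-enoic acid
Product: 21 (2Z)-2-(acetoxymethyl)but-2-enoic acid
Conditions: Ac2O, pyridine, CH2Cl2, 0 °C → rt; then H2O
Reagents that add atoms: acetic anhydride, CC(=O)OC(C)=O
Why: acetylation of the primary alcohol; the aqueous work-up hydrolyses any mixed anhydride at the acid, and the alkene geometry is not at risk under these conditions.

Step 16
Reactants: 21 (2Z)-2-(acetoxymethyl)but-2-enoic acid; 15 1-[(2R,3S)-6-[tert-butyl(dimethyl)silyl]oxy-3-hydroxy-2-(prop-1-en-2-yl)-2,3-dihydro-1-benzofuran-5-yl]ethan-1-one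
Product: 23 (2R,3S)-5-acetyl-6-[tert-butyl(dimethyl)silyl]oxy-2-(prop-1-en-2-yl)-2,3-dihydro-1-benzofuran-3-yl (2Z)-2-(acetoxymethyl)but-2-enoate, via mixed trichlorobenzoic anhydride 22 (not isolated)
Conditions: 21, 2,4,6-trichlorobenzoyl chloride, Et3N, THF, rt; filter; then 15, toluene, 80 °C (no DMAP)
Reagents that add atoms: none
Why: Yamaguchi-type esterification through mixed anhydride 22: the C3 hydroxyl should attack the less hindered acyl group, and leaving out nucleophilic catalysts should preserve both the Z alkene and the allylic acetate; acylation is at oxygen, so C3 keeps its configuration.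

Step 17
Reactants: 23 (2R,3S)-5-acetyl-6-[tert-butyl(dimethyl)silyl]oxy-2-(prop-1-en-2-yl)-2,3-dihydro-1-benzofuran-3-yl (2Z)-2-(acetoxymethyl)but-2-enoate
Product: 24 (2R,3S)-5-acetyl-6-hydroxy-2-(prop-1-en-2-yl)-2,3-dihydro-1-benzofuran-3-yl (2Z)-2-(acetoxymethyl)but-2-enoate (target, CNP0193314.3)
Conditions: Bu4NF, AcOH (1:1.5), THF, 0 °C
Reagents that add atoms: none
Why: buffered fluoride cleaves the aryl silyl ether ortho to the acetyl group; keeping the phenol protonated should prevent loss of the C3 carboxylate through a p-quinone methide.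

**Compound list**

1 | 3-methylbut-2-en-1-yl acetate (prenyl acetate) | CC(C)=CCOC(C)=O | starting material
2 | (2E)-4-hydroxy-3-methylbut-2-en-1-yl acetate | CC(=O)OC/C=C(\C)CO | intermediate
3 | (2E)-4-[tert-butyl(dimethyl)silyl]oxy-3-methylbut-2-en-1-yl acetate | CC(=O)OC/C=C(\C)CO[Si](C)(C)C(C)(C)C | intermediate
4 | (2E)-4-[tert-butyl(dimethyl)silyl]oxy-3-methylbut-2-en-1-ol | OC/C=C(\C)CO[Si](C)(C)C(C)(C)C | intermediate
5 | (2E)-4-[tert-butyl(dimethyl)silyl]oxy-3-methylbut-2-enal | O=C/C=C(\C)CO[Si](C)(C)C(C)(C)C | intermediate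
6 | (1S)-2-hydroxy-1,2,2-triphenylethyl acetate, (S)-HYTRA | CC(=O)O[C@@H](c1ccccc1)C(O)(c1ccccc1)c1ccccc1 | starting material
7 | (1S)-2-hydroxy-1,2,2-triphenylethyl (3S,4E)-6-[tert-butyl(dimethyl)silyl]oxy-3-hydroxy-5-methylhex-4-enoate | O=C(C[C@H](O)/C=C(\C)CO[Si](C)(C)C(C)(C)C)O[C@@H](c1ccccc1)C(O)(c1ccccc1)c1ccccc1 | intermediate
8 | methyl (3S,4E)-6-[tert-butyl(dimethyl)silyl]oxy-3-hydroxy-5-methylhex-4-enoate | COC(=O)C[C@H](O)/C=C(\C)CO[Si](C)(C)C(C)(C)C | intermediate (key-step precursor)
9 | 3-(ethoxymethylidene)pentane-2,4-dione | CCOC=C(C(C)=O)C(C)=O | starting material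
10 | methyl (3R,4E)-2-(2-acetyl-3-oxobut-1-en-1-yl)-6-[tert-butyl(dimethyl)silyl]oxy-3-hydroxy-5-methylhex-4-enoate (both C2 epimers, present as lithium salt) | COC(=O)C(C=C(C(C)=O)C(C)=O)[C@H](O)/C=C(\C)CO[Si](C)(C)C(C)(C)C | intermediate (not isolated)
11 | 1-[5-[(1R,2E)-4-[tert-butyl(dimethyl)silyl]oxy-1-hydroxy-3-methylbut-2-en-1-yl]-2,4-dihydroxyphenyl]ethan-1-one | CC(=O)c1cc([C@H](O)/C=C(\C)CO[Si](C)(C)C(C)(C)C)c(O)cc1O | intermediate (key-step product)
12 | 1-[5-[(1R,2E)-1,4-dihydroxy-3-methylbut-2-en-1-yl]-2,4-dihydroxyphenyl]ethan-1-one | CC(=O)c1cc([C@H](O)/C=C(\C)CO)c(O)cc1O | intermediate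
13 | (2E,4R)-4-(5-acetyl-2,4-dihydroxyphenyl)-4-hydroxy-2-methylbut-2-en-1-yl acetate | CC(=O)c1cc([C@H](O)/C=C(\C)COC(C)=O)c(O)cc1O | intermediate
14 | 1-[(2R,3S)-3,6-dihydroxy-2-(prop-1-en-2-yl)-2,3-dihydro-1-benzofuran-5-yl]ethan-1-one | C=C(C)[C@H]1Oc2cc(O)c(C(C)=O)cc2[C@@H]1O | intermediate
15 | 1-[(2R,3S)-6-[tert-butyl(dimethyl)silyl]oxy-3-hydroxy-2-(prop-1-en-2-yl)-2,3-dihydro-1-benzofuran-5-yl]ethan-1-one | C=C(C)[C@H]1Oc2cc(O[Si](C)(C)C(C)(C)C)c(C(C)=O)cc2[C@@H]1O | intermediate
16 | (2E)-but-2-enal (crotonaldehyde) | C/C=C/C=O | starting material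
17 | 2,3-dibromobutanal (racemic) | CC(Br)C(Br)C=O | intermediate (not isolated)
18 | (2Z)-2-bromobut-2-enal | C/C=C(\Br)C=O | intermediate
19 | (2Z)-2-bromobut-2-en-1-ol | C/C=C(\Br)CO | intermediate
20 | (2Z)-2-(hydroxymethyl)but-2-enoic acid | C/C=C(\C(=O)O)CO | intermediate
21 | (2Z)-2-(acetoxymethyl)but-2-enoic acid | C/C=C(\C(=O)O)COC(C)=O | intermediate
22 | (2Z)-2-(acetoxymethyl)but-2-enoic 2,4,6-trichlorobenzoic anhydride | C/C=C(\C(=O)OC(=O)c1c(Cl)cc(Cl)cc1Cl)COC(C)=O | intermediate (not isolated)
23 | (2R,3S)-5-acetyl-6-[tert-butyl(dimethyl)silyl]oxy-2-(prop-1-en-2-yl)-2,3-dihydro-1-benzofuran-3-yl (2Z)-2-(acetoxymethyl)but-2-enoate | C=C(C)[C@H]1Oc2cc(O[Si](C)(C)C(C)(C)C)c(C(C)=O)cc2[C@@H]1OC(=O)/C(=C\C)COC(C)=O | intermediate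
24 | (2R,3S)-5-acetyl-6-hydroxy-2-(prop-1-en-2-yl)-2,3-dihydro-1-benzofuran-3-yl (2Z)-2-(acetoxymethyl)but-2-enoate | C=C(C)[C@H]1Oc2cc(O)c(C(C)=O)cc2[C@@H]1OC(=O)/C(=C\C)COC(C)=O | target

**Step count**

Total: 17 steps. Longest linear sequence: 13 steps (steps 1–11, 16, 17); the side-chain acid takes 4 steps (12–15).

**Steps most likely to fail**

1. Step 7 (proposed new method). The strongly basic dianion may take a proton from an acetyl group of 9 instead of adding to it. The ring may also close through the enolate oxygen to a 2-pyranone instead of through carbon, or the adduct may undergo retro-aldol cleavage before C3a is deprotonated.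
Fallback with known chemistry: ring A is bought and the C3–C3a bond is made by catalytic asymmetric aryl transfer. It sets out from enal 5 and comes back at tetraol 12. Commercial 4,6-dibromoresorcinol is silylated (iPr3SiCl, imidazole) to 1,5-dibromo-2,4-bis(triisopropylsilyloxy)benzene F1. One bromine is exchanged (nBuLi, tBuOMe, −78 °C), the aryllithium is converted into the mixed aryl(butyl)zinc (ZnCl2, then nBuLi), and lithium chloride is sequestered with N,N,N',N'-tetraethylethylenediamine. Addition to 5 with catalytic (−)-3-exo-morpholinoisoborneol should deliver the aryl group to the Si face of the aldehyde and give (1R,2E)-1-[5-bromo-2,4-bis(triisopropylsilyloxy)phenyl]-4-[tert-butyl(dimethyl)silyl]oxy-3-methylbut-2-en-1-ol F2. Stille coupling of the remaining bromide with tributyl(1-ethoxyvinyl)stannane (Pd(PPh3)4, toluene, 90 °C) gives the enol ether (1R,2E)-4-[tert-butyl(dimethyl)silyl]oxy-1-[5-(1-ethoxyethenyl)-2,4-bis(triisopropylsilyloxy)phenyl]-3-methylbut-2-en-1-ol F3. Hydrolysis with dilute aqueous oxalic acid gives the ketone 1-[5-[(1R,2E)-4-[tert-butyl(dimethyl)silyl]oxy-1-hydroxy-3-methylbut-2-en-1-yl]-2,4-bis(triisopropylsilyloxy)phenyl]ethan-1-one F4. Global desilylation (Bu4NF, AcOH, THF, 0 °C) gives 12.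

2. Step 10. The C3 centre may transmit its configuration only weakly to C2, because the π-allyl faces equilibrate, so a cis/trans mixture may form. Attack by the C3 hydroxyl or β-hydride loss from the π-allyl complex may also compete.
Fallback: a stereospecific epoxide opening replaces the π-allyl closure. It sets out from acetate 13 and comes back at 14. Hydroxyl-directed epoxidation (m-CPBA, NaHCO3, CH2Cl2, 0 °C) under A(1,3)-strain control should give the threo epoxide [(2R,3R)-3-[(S)-(5-acetyl-2,4-dihydroxyphenyl)(hydroxy)methyl]-2-methyloxiran-2-yl]methyl acetate F5. With K2CO3 in MeOH the C7a phenoxide should open the epoxide at the secondary carbon in a 5-exo mode with inversion, which fixes the trans relation. The acetate is cleaved in the same flask, giving 1-[(2S,3S)-2-[(2R)-1,2-dihydroxypropan-2-yl]-3,6-dihydroxy-2,3-dihydro-1-benzofuran-5-yl]ethan-1-one F6. The 1,2-diol is closed with 1,1'-thiocarbonyldiimidazole (THF, rt) to the cyclic thionocarbonate 1-[(2S,3S)-3,6-dihydroxy-2-[(4R)-4-methyl-2-sulfanylidene-1,3-dioxolan-4-yl]-2,3-dihydro-1-benzofuran-5-yl]ethan-1-one F7. Corey–Winter olefination with 1,3-dimethyl-2-phenyl-1,3,2-diazaphospholidine (THF, 40 °C) unveils the isopropenyl group and gives 14.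

3. Step 16. Acyl transfer to the hindered benzylic alcohol may be slow at the temperature where the Z acyl unit begins to isomerise or the allylic acetate to migrate. The C3–O bond may also ionise on prolonged heating.
Fallback: strain-driven acylation with a β-lactone instead of activation of the free acid. It sets out from bromo alcohol 19 and alcohol 15 and comes back at 23. Palladium-catalysed carbonylative lactonisation of 19 (PdCl2(PPh3)2 cat., CO, Et3N, THF, 50 °C) proceeds with retention at the vinyl carbon and gives (3Z)-3-ethylideneoxetan-2-one F8. The lithium alkoxide of 15 (LiN(SiMe3)2, THF, −78 °C) opens F8 at the acyl carbon to give (2R,3S)-5-acetyl-6-[tert-butyl(dimethyl)silyl]oxy-2-(prop-1-en-2-yl)-2,3-dihydro-1-benzofuran-3-yl (2Z)-2-(hydroxymethyl)but-2-enoate F9. Acetylation of the liberated primary alcohol (Ac2O, pyridine, 0 °C) gives 23.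

**Further compounds**

F1 | step 7 | 1,5-dibromo-2,4-bis(triisopropylsilyloxy)benzene | CC(C)[Si](Oc1cc(O[Si](C(C)C)(C(C)C)C(C)C)c(Br)cc1Br)(C(C)C)C(C)C
F2 | step 7 | (1R,2E)-1-[5-bromo-2,4-bis(triisopropylsilyloxy)phenyl]-4-[tert-butyl(dimethyl)silyl]oxy-3-methylbut-2-en-1-ol | CC(C)[Si](Oc1cc(O[Si](C(C)C)(C(C)C)C(C)C)c([C@H](O)/C=C(\C)CO[Si](C)(C)C(C)(C)C)cc1Br)(C(C)C)C(C)C
F3 | step 7 | (1R,2E)-4-[tert-butyl(dimethyl)silyl]oxy-1-[5-(1-ethoxyethenyl)-2,4-bis(triisopropylsilyloxy)phenyl]-3-methylbut-2-en-1-ol | C=C(OCC)c1cc([C@H](O)/C=C(\C)CO[Si](C)(C)C(C)(C)C)c(O[Si](C(C)C)(C(C)C)C(C)C)cc1O[Si](C(C)C)(C(C)C)C(C)C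
F4 | step 7 | 1-[5-[(1R,2E)-4-[tert-butyl(dimethyl)silyl]oxy-1-hydroxy-3-methylbut-2-en-1-yl]-2,4-bis(triisopropylsilyloxy)phenyl]ethan-1-one | CC(=O)c1cc([C@H](O)/C=C(\C)CO[Si](C)(C)C(C)(C)C)c(O[Si](C(C)C)(C(C)C)C(C)C)cc1O[Si](C(C)C)(C(C)C)C(C)C
F5 | step 10 | [(2R,3R)-3-[(S)-(5-acetyl-2,4-dihydroxyphenyl)(hydroxy)methyl]-2-methyloxiran-2-yl]methyl acetate | CC(=O)c1cc([C@H](O)[C@H]2O[C@]2(C)COC(C)=O)c(O)cc1O
F6 | step 10 | 1-[(2S,3S)-2-[(2R)-1,2-dihydroxypropan-2-yl]-3,6-dihydroxy-2,3-dihydro-1-benzofuran-5-yl]ethan-1-one | C[C@@](O)(CO)[C@H]1Oc2cc(O)c(C(C)=O)cc2[C@@H]1O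
F7 | step 10 | 1-[(2S,3S)-3,6-dihydroxy-2-[(4R)-4-methyl-2-sulfanylidene-1,3-dioxolan-4-yl]-2,3-dihydro-1-benzofuran-5-yl]ethan-1-one | C[C@@]1(COC(=S)O1)[C@H]1Oc2cc(O)c(C(C)=O)cc2[C@@H]1O
F8 | step 16 | (3Z)-3-ethylideneoxetan-2-one | C/C=C1\C(=O)OC1
F9 | step 16 | (2R,3S)-5-acetyl-6-[tert-butyl(dimethyl)silyl]oxy-2-(prop-1-en-2-yl)-2,3-dihydro-1-benzofuran-3-yl (2Z)-2-(hydroxymethyl)but-2-enoate | C=C(C)[C@H]1Oc2cc(O[Si](C)(C)C(C)(C)C)c(C(C)=O)cc2[C@@H]1OC(=O)/C(=C\C)CO
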